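**Plan**

Locants follow guaiane numbering: C1/C5 ring fusion, C4 with methyl C15, C10 with methyl C14, C7 with C11, oxygen on C8; Ts = 4-methylphenylsulfonyl.
Cuts, in retrosynthetic order: the ferulate acyl–O8 bond; the C1=C10 alkene back to a C1–O–C8 ether bridge with Ts on C10; the two C11–CH3 bonds back to a C11 ester; the C–H bonds at C4, C5 and C7 back to a C4=C5–C6=C7 dienoate (C7–C11 from a C7 ketone); then C8–C9 and C1–C10 together; then O–C8 (diazoketone); then the cyclopentenone (aldol, Stetter).
Enabling feature: O8 and the alkene carbon C1 lie 1,4 across C9–C10, so the homoallylic alcohol C8(O)–C9–C10=C1 of the seven-membered ring is the opened form of an 8-oxabicyclo[3.2.1]octane. Its C8–O–C1 unit is a carbonyl ylide built from the C1 carbonyl of ring A and a carbenoid at C8, and C9=C10 is the dipolarophile.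
Forward ring order: ring A (cyclopentenone) first; then, in one operation, the six-membered oxonium ylide ring, the seven-membered carbocycle and the oxygen bridge; the bridge is opened in step 10 and the ferulate is attached last.
Stereochemistry: C1 and C8 (absolute) from the chiral dirhodium carboxylate in the cycloaddition; C4, C5 and C7 from one hydrogenation on the face of the oxygen bridge; C10 is erased; the E cinnamate geometry is bought.

Key step: step 5

The enantiomer of the dirhodium carboxylate that gives the (1S,8S) cycloadduct is used in step 5.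
Remark: C10 is carried as a mixture of epimers from the cycloadduct to the last sulfone, since it becomes sp2 in step 10.

**Route**

Step 1
Reactants: 1 methyl 4-oxobutanoate; 2 but-3-en-2-one (methyl vinyl ketone)
Product: 3 methyl 4,7-dioxooctanoate
Conditions: 3-benzyl-5-(2-hydroxyethyl)-4-methylthiazolium chloride (10 mol %), Et3N, EtOH, 80 °C
Reagents that add atoms: none
Why: Stetter reaction: the thiazolylidene turns the aldehyde into an acyl-anion equivalent that adds 1,4 to the enone, a standard entry to 2,5-diketones; no stereocentre is formed.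

Step 2
Reactants: 3 methyl 4,7-dioxooctanoate
Product: 5 2-(2-methyl-5-oxocyclopent-1-en-1-yl)acetic acid, via sodium 4,7-dioxooctanoate 4 (not isolated)
Conditions: 2% aq NaOH, reflux; then HCl to pH 2
Reagents that add atoms: sodium hydroxide, [Na+].[OH-]
Why: Saponification and intramolecular aldol condensation of the 2,5-diketone under thermodynamic control should give the tetrasubstituted 2,3-disubstituted cyclopentenone, as in dihydrojasmone-type ring closures; no stereocentre.

Step 3
Reactants: 5 2-(2-methyl-5-oxocyclopent-1-en-1-yl)acetic acid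
Product: 7 1-diazo-3-(2-methyl-5-oxocyclopent-1-en-1-yl)propan-2-one, via ethyl carbonic mixed anhydride 6 (not isolated)
Conditions: ClCO2Et, Et3N, THF, −15 °C; then CH2N2, Et2O, 0 °C to rt
Reagents that add atoms: diazomethane, C=[N+]=[N-]
Why: Acylation of diazomethane by a mixed carbonic anhydride (first stage of the Arndt–Eistert sequence) is mild enough for the γ-keto acid and the hindered enone; no stereocentre.

Step 4
Reactants: 8 sodium 4-methylbenzenesulfinate; 9 2-bromopropene
Product: 10 1-methyl-4-(prop-1-en-2-ylsulfonyl)benzene (isopropenyl p-tolyl sulfone)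
Conditions: Pd2(dba)3 (2.5 mol %), Xantphos (5 mol %), Cs2CO3, n-Bu4NCl, toluene, 80 °C, sealed tube
Reagents that add atoms: none
Why: Palladium-catalysed C–S coupling of a sulfinate salt with a vinyl bromide (oxidative addition, S-ligation, reductive elimination) is an established route to vinyl sulfones; no stereocentre.

Step 5
Reactants: 7 1-diazo-3-(2-methyl-5-oxocyclopent-1-en-1-yl)propan-2-one; 10 isopropenyl p-tolyl sulfone
Product: 12 (1S,8S)-1,8-epoxy-10-(4-methylphenylsulfonyl)-11,12,13-trinorguai-4-en-7-one (both C10 epimers), via carbonyl ylide 11 (not isolated)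
Conditions: Rh2(TCPTTL)4 [dirhodium tetrakis(N-tetrachlorophthaloyl-tert-leucinate)] (1 mol %, enantiomer giving 12), 10 (4 equiv), PhCF3, 0 °C, slow addition of 7
Reagents that add atoms: none
Why: The divalent rhodium carboxylate expels N2 from 7 to give a carbenoid at C8; the cyclopentenone oxygen, held syn to C6 by ring A, adds to it and closes the six-membered oxonium ring of ylide 11 (O, C1, C5, C6, C7, C8); the C8–O–C1 dipole then adds suprafacially across C9=C10 of 10 in a concerted, asynchronous [3+2] cycloaddition that forms C8–C9 and C1–C10 and thereby closes the seven-membered carbocycle and the oxolane ring of an 8-oxabicyclo[3.2.1]octane. The closest known type is the tandem carbenoid cyclization–cycloaddition of 1-diazo-2,5-diones with electron-poor 2π partners, including its enantioselective form with chiral dirhodium N-phthaloyl amino-acid carboxylates. The regioselectivity needed (CH2 of 10 to C8, sulfonyl carbon to C1) follows from polarization: C8, next to the C7 carbonyl, is the nucleophilic enolate-like terminus and pairs with the electrophilic β-carbon of the vinyl sulfone, while the oxocarbenium-like C1 pairs with the sulfonyl-bearing carbon. C1 and C8 are tied cis by the oxygen bridge and their absolute sense is set by the chiral carboxylate ligands on the rhodium-associated ylide, which screen one face of the planar dipole; C10 forms as an exo/endo mixture, which is harmless. Chemoselectivity rests on the six-membered closure onto oxygen outrunning cyclopropanation of the electron-poor tetrasubstituted C4=C5 bond, on excess 10 with slow addition of 7 to suppress 1,4-proton shift and dimerization of the ylide, and on the locked s-trans relation of C8 and C4, which rules out addition across the extended dipole.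

Step 6
Reactants: 12 (1S,8S)-1,8-epoxy-10-Ts-11,12,13-trinorguai-4-en-7-one
Product: 13 (1S,8S)-1,8-epoxy-10-(4-methylphenylsulfonyl)-11,12,13-trinorguaia-4,6-dien-7-yl trifluoromethanesulfonate
Conditions: KN(SiMe3)2, THF, −78 °C; then PhNTf2, −78 °C to 0 °C
Reagents that add atoms: N-phenylbis(trifluoromethanesulfonimide), O=S(=O)(N(c1ccccc1)S(=O)(=O)C(F)(F)F)C(F)(F)F
Why: Enolate O-triflation: deprotonation can occur only at the allylic C6 (C8 is a bridgehead and cannot enolize), and the dienolate is sulfonylated on oxygen; no new stereocentre.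

Step 7
Reactants: 13 dienyl triflate
Product: 14 methyl (1S,8S)-1,8-epoxy-10-(4-methylphenylsulfonyl)-12,13-dinorguaia-4,6-dien-11-oate
Conditions: Pd(OAc)2 (5 mol %), PPh3 (10 mol %), CO (1 atm), MeOH, Et3N, DMF, 40 °C
Reagents that add atoms: carbon monoxide, [C-]#[O+]; methanol, CO
Why: Palladium-catalysed alkoxycarbonylation of a vinyl triflate (oxidative addition, CO insertion, methanolysis) installs C11 at the ester level on C7; no new stereocentre.

Step 8
Reactants: 14 dienoate
Product: 15 methyl (1S,4S,5S,7S,8S)-1,8-epoxy-10-(4-methylphenylsulfonyl)-12,13-dinorguaian-11-oate (H4, H5 and H7 on the face of the bridge oxygen)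
Conditions: H2 (3 bar), PtO2, EtOAc, rt
Reagents that add atoms: none
Why: Catalytic hydrogenation under substrate control: the transoid dienoate should take up hydrogen only from the face of the oxygen bridge, because the other face lies under the C9–C10 bridge with its quaternary sulfonyl carbon, so H4, H5 and H7 all arrive syn to the bridge oxygen and set (4S,5S,7S); PtO2 is chosen to limit hydrogenolysis of the allylic C–O bonds and to leave the arene intact.

Step 9
Reactants: 15 saturated ester
Product: 17 (1S,4S,5S,7S,8S)-1,8-epoxy-10-(4-methylphenylsulfonyl)guaian-11-ol, via methyl ketone 16 (not isolated)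
Conditions: MeMgBr (4 equiv), THF, 0 °C to rt; aq NH4Cl
Reagents that add atoms: methylmagnesium bromide, C[Mg]Br
Why: Double Grignard addition to the ester gives the tertiary carbinol; the sulfone has no α-hydrogen and is inert, and C7 already holds its thermodynamically preferred equatorial substituent, so enolization cannot erode it.

Step 10
Reactants: 17 tertiary alcohol
Product: 19 (4S,5S,7S,8S)-guai-1(10)-ene-8,11-diol, via dilithiated C10 carbanion alkoxide 18 (not isolated)
Conditions: n-BuLi (1.0 equiv), THF, −78 °C; then LiC10H8 (lithium naphthalenide, 2.5 equiv), −78 °C; aq NH4Cl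
Reagents that add atoms: none
Why: Julia-type reductive elimination of a β-alkoxy sulfone (the sulfone counterpart of the Boord olefin synthesis): two-electron reduction cleaves the tertiary C10–S bond, and the C10 carbanion, whose endo lobe is nearly antiperiplanar to C1–O, expels the bridging alkoxide to give the C1=C10 alkene and the C8 alkoxide with C8 untouched; the hydroxyl is lithiated first so that it cannot protonate the carbanion.

Step 11
Reactants: 19 (4S,5S,7S,8S)-guai-1(10)-ene-8,11-diol; 20 (E)-4-acetoxy-3-methoxycinnamic acid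
Product: 21 (4S,5S,7S,8S)-11-hydroxyguai-1(10)-en-8-yl (E)-3-(4-acetoxy-3-methoxyphenyl)prop-2-enoate
Conditions: DCC, DMAP (0.2 equiv), CH2Cl2, 0 °C to rt
Reagents that add atoms: none
Why: Steglich esterification acylates the secondary C8 hydroxyl and leaves the tertiary C11 hydroxyl alone; C8 is not touched at carbon, so its configuration is retained, and the acetate keeps the phenol from competing.

Step 12
Reactants: 21 acetyl-protected ester
Product: 22 (4S,5S,7S,8S)-11-hydroxyguai-1(10)-en-8-yl (E)-3-(4-hydroxy-3-methoxyphenyl)prop-2-enoate (target, CNP0241038.1)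
Conditions: pyrrolidine (3 equiv), CH2Cl2, 0 °C
Reagents that add atoms: none
Why: Chemoselective aminolysis: the aryl acetate is far more electrophilic than the hindered secondary cinnamate, so the phenol should be freed without ester cleavage or conjugate addition.

**Compound list**

1 | methyl 4-oxobutanoate | COC(=O)CCC=O | starting material
2 | but-3-en-2-one (methyl vinyl ketone) | CC(=O)C=C | starting material
3 | methyl 4,7-dioxooctanoate | COC(=O)CCC(=O)CCC(C)=O | intermediate
4 | sodium 4,7-dioxooctanoate (not isolated) | [Na+].[O-]C(=O)CCC(=O)CCC(C)=O | intermediate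
5 | 2-(2-methyl-5-oxocyclopent-1-en-1-yl)acetic acid | CC1=C(CC(=O)O)C(=O)CC1 | intermediate
6 | ethyl carbonic 2-(2-methyl-5-oxocyclopent-1-en-1-yl)acetic anhydride (not isolated) | CCOC(=O)OC(=O)CC1=C(C)CCC1=O | intermediate
7 | 1-diazo-3-(2-methyl-5-oxocyclopent-1-en-1-yl)propan-2-one | CC1=C(CC(=O)C=[N+]=[N-])C(=O)CC1 | intermediate
8 | sodium 4-methylbenzenesulfinate | [Na+].[O-]S(=O)c1ccc(C)cc1 | starting material
9 | 2-bromopropene | CC(Br)=C | starting material
10 | 1-methyl-4-(prop-1-en-2-ylsulfonyl)benzene | CC(=C)S(=O)(=O)c1ccc(C)cc1 | intermediate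
11 | six-membered carbonyl ylide (C8 carbanion, O+=C1 oxonium; not isolated) | CC1=C2CC(=O)[CH-][O+]=C2CC1 | intermediate
12 | (1S,8S)-1,8-epoxy-10-(4-methylphenylsulfonyl)-11,12,13-trinorguai-4-en-7-one, C10 epimers | O=C1CC2=C(C)CC[C@]23O[C@H]1CC3(C)S(=O)(=O)c1ccc(C)cc1 | intermediate
13 | (1S,8S)-1,8-epoxy-10-(4-methylphenylsulfonyl)-11,12,13-trinorguaia-4,6-dien-7-yl trifluoromethanesulfonate | O=S(=O)(OC1=CC2=C(C)CC[C@]23O[C@H]1CC3(C)S(=O)(=O)c1ccc(C)cc1)C(F)(F)F | intermediate
14 | methyl (1S,8S)-1,8-epoxy-10-(4-methylphenylsulfonyl)-12,13-dinorguaia-4,6-dien-11-oate | COC(=O)C1=CC2=C(C)CC[C@]23O[C@H]1CC3(C)S(=O)(=O)c1ccc(C)cc1 | intermediate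
15 | methyl (1S,4S,5S,7S,8S)-1,8-epoxy-10-(4-methylphenylsulfonyl)-12,13-dinorguaian-11-oate | COC(=O)[C@H]1C[C@H]2[C@@H](C)CC[C@]23O[C@H]1CC3(C)S(=O)(=O)c1ccc(C)cc1 | intermediate
16 | (1S,4S,5S,7S,8S)-1,8-epoxy-10-(4-methylphenylsulfonyl)-13-norguaian-11-one (not isolated) | CC(=O)[C@H]1C[C@H]2[C@@H](C)CC[C@]23O[C@H]1CC3(C)S(=O)(=O)c1ccc(C)cc1 | intermediate
17 | (1S,4S,5S,7S,8S)-1,8-epoxy-10-(4-methylphenylsulfonyl)guaian-11-ol | CC(C)(O)[C@H]1C[C@H]2[C@@H](C)CC[C@]23O[C@H]1CC3(C)S(=O)(=O)c1ccc(C)cc1 | intermediate
18 | dilithium salt of the C10 carbanion of 1,8-epoxyguaian-11-olate (not isolated) | CC(C)([O-])[C@H]1C[C@H]2[C@@H](C)CC[C@]23O[C@H]1C[C-]3C.[Li+].[Li+] | intermediate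
19 | (4S,5S,7S,8S)-guai-1(10)-ene-8,11-diol | CC(C)(O)[C@H]1C[C@H]2[C@@H](C)CCC2=C(C)C[C@@H]1O | intermediate
20 | (E)-4-acetoxy-3-methoxycinnamic acid | COc1cc(/C=C/C(=O)O)ccc1OC(C)=O | starting material
21 | (4S,5S,7S,8S)-11-hydroxyguai-1(10)-en-8-yl (E)-3-(4-acetoxy-3-methoxyphenyl)prop-2-enoate | COc1cc(/C=C/C(=O)O[C@H]2CC(C)=C3CC[C@H](C)[C@@H]3C[C@@H]2C(C)(C)O)ccc1OC(C)=O | intermediate
22 | (4S,5S,7S,8S)-11-hydroxyguai-1(10)-en-8-yl (E)-3-(4-hydroxy-3-methoxyphenyl)prop-2-enoate | COc1cc(/C=C/C(=O)O[C@H]2CC(C)=C3CC[C@H](C)[C@@H]3C[C@@H]2C(C)(C)O)ccc1O | target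

**Step count and risks**

Total steps: 12. Longest linear sequence: 11 steps (steps 1–3 and 5–12); step 4 is a one-step side branch.

Step 5 (key step). What may go wrong: the chiral catalyst may discriminate the two faces of the ylide poorly with this 1,1-disubstituted vinyl sulfone, or capture may be slow enough for the ylide to collapse by proton shift. Fallback, from 7 back to 12, with auxiliary control in place of catalyst control: commercial, diastereomerically pure menthyl 4-methylbenzenesulfinate and isopropenylmagnesium bromide should give, by the Andersen synthesis with inversion at sulfur, 1-methyl-4-(prop-1-en-2-ylsulfinyl)benzene F1, made in the enantiomeric series that leads mainly to the (1S,8S) adduct. Compound 7 is then decomposed with achiral Rh2(OAc)4 in the presence of F1, so that the sulfinyl group differentiates the alkene faces. The two diastereomeric adducts, (1S,8S)-1,8-epoxy-10-(4-methylphenylsulfinyl)-11,12,13-trinorguai-4-en-7-one F2 and its (1R,8R) diastereomer F3, are separated on silica. F2 is oxidized at sulfur with KHSO5 in aqueous MeOH to give 12.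

Step 8. What may go wrong: hydrogenolysis of the allylic C1–O or C8–O bond, stalling at the tetrasubstituted C4=C5 bond, or incomplete face selection at C7. Fallback, from 12 back to 15, dividing the task and using thermodynamic control at C7: the isolated C4=C5 bond of ketone 12 is hydrogenated with [Ir(cod)(PCy3)(py)]PF6 in CH2Cl2, which binds the bridge oxygen and delivers H2 to that face, to give (1S,4S,5S,8S)-1,8-epoxy-10-(4-methylphenylsulfonyl)-11,12,13-trinorguaian-7-one F4. Triflation as in step 6 gives the C6=C7 enol triflate of F4 F5, and methoxycarbonylation as in step 7 gives the corresponding methyl 12,13-dinorguai-6-en-11-oate F6. Conjugate reduction of F6 with [(Ph3P)CuH]6 followed by NaOMe in MeOH equilibrates the ester to the equatorial position anti to the bridge oxygen, which is 15.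

Step 10. What may go wrong: the C10 intermediate may be quenched by hydrogen capture or protonation before it expels the alkoxide (plain desulfonylation), or the alkoxide may interfere with electron transfer. Fallback, from 15 back to 19, reordering the end game: the bridge is opened at the ester stage by single-electron reduction with SmI2 and HMPA in THF, which tolerates the ester and needs no organolithium, to give methyl (4S,5S,7S,8S)-8-hydroxy-12,13-dinorguai-1(10)-en-11-oate F7. Excess MeMgBr then converts F7 into 19.

**Further compounds**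

F1 | step 5 | 1-methyl-4-(prop-1-en-2-ylsulfinyl)benzene (one enantiomer; the structures of F1–F3 do not show the hand of the sulfinyl group) | CC(=C)S(=O)c1ccc(C)cc1
F2 | step 5 | (1S,8S)-1,8-epoxy-10-(4-methylphenylsulfinyl)-11,12,13-trinorguai-4-en-7-one, sulfur configuration retained from F1 | O=C1CC2=C(C)CC[C@]23O[C@H]1CC3(C)S(=O)c1ccc(C)cc1
F3 | step 5 | (1R,8R) diastereomer of F2, same sulfur configuration | O=C1CC2=C(C)CC[C@@]23O[C@@H]1CC3(C)S(=O)c1ccc(C)cc1
F4 | step 8 | (1S,4S,5S,8S)-1,8-epoxy-10-(4-methylphenylsulfonyl)-11,12,13-trinorguaian-7-one | O=C1C[C@H]2[C@@H](C)CC[C@]23O[C@H]1CC3(C)S(=O)(=O)c1ccc(C)cc1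
F5 | step 8 | C6=C7 enol trifluoromethanesulfonate of F4 | O=S(=O)(OC1=C[C@H]2[C@@H](C)CC[C@]23O[C@H]1CC3(C)S(=O)(=O)c1ccc(C)cc1)C(F)(F)F
F6 | step 8 | methyl 1,8-epoxy-10-(4-methylphenylsulfonyl)-12,13-dinorguai-6-en-11-oate, C1, C4, C5 and C8 as in F4 | COC(=O)C1=C[C@H]2[C@@H](C)CC[C@]23O[C@H]1CC3(C)S(=O)(=O)c1ccc(C)cc1
F7 | step 10 | methyl (4S,5S,7S,8S)-8-hydroxy-12,13-dinorguai-1(10)-en-11-oate | COC(=O)[C@H]1C[C@H]2[C@@H](C)CCC2=C(C)C[C@@H]1O
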